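The runs come from a simulation with constants of no real substance, noise included.

The ash run lost starting material far faster in its first 3.00 min than between 15.0 min and 50.0 min.

| setting | ash | red | teal | amber |
|---|---|---|---|---|
| starting material | 30 mM | 20 mM | 20 mM | 20 mM |
| protic impurity | 6 mM | 6.00 mM | 6.00 mM | 6.00 mM |
| remark | run made earlier |  |  |  |
| time |  | 3.0 h | 10 h | 25 h |

ash run (percent of the starting material charged)

| time / min | starting material / % | product / % |
|---|---|---|
| 3.00 | 86 | 1 |
| 8.00 | 83 | 0 |
| 15.0 | 80 | 1 |
| 25.0 | 78 | 3 |
| 30.0 | 78 | 0 |
| 40.0 | 76 | 1 |
| 50.0 | 75 | 4 |

(scatter of a reading: 1.5 percentage points)



* which of these there is most of at the end, counted by the starting material in it, red (product / starting material)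
* which of these there is most of at the end, counted by the starting material in it, teal (product / starting material)
* which of these there is most of at the end, counted by the starting material in it, amber (product / starting material)
* final amount of the leader among these, as a percentage of the starting material charged, in red
* final amount of the leader among these, as a percentage of the starting material charged, in teal
* final amount of the leader among these, as a percentage of the starting material charged, in amber

I read the fast part as protic impurity quenching starting material one for one, with the impurity as the limiting reagent: 6 mM in 30 mM is 20.0%, about what ash had lost by 15.0 min. So I froze one quantity, the usable share, the part of the charge still able to become product once the quench is over 70.0%: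

u = (c(starting material) − c(protic impurity)) / c(starting material)

Two extreme flasks could be solved in the head. With the slow step frozen, starting material stays at u and product at nothing; with it finished, starting material is gone and product stands at u. The real flask lies between them on one line, starting material + product = u, so the leader holds at least 35.0%. Ash at its last reading summed to 79.0%, against its own u of 80.0%.

For the place on that line I read a time constant from the ash tail, rough given the scatter, and treated the tail as a plain decay:

τ = 9.04 h
crossing, τ·ln(2) = 6.27 h
red, starting material: 50.2%
teal, product: 46.8%
amber, product: 65.6%

The forecast named starting material at 58% in red, starting material at 39% in teal, where I differed, and product at 52% in amber, saying of teal: “This is close and could flip”.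

The flasks gave starting material at 56.1% in red, product at 69.9% in teal and product at 70.0% in amber.

    starting material + 2 product → 3 product (k = 120 /M²/min)
    starting material + protic impurity → quenched substrate (k = 9.00 /M/min)
    starting material → product (k = 9.40 × 10⁻⁴ /min)

Red's two species summed to 70.0%, which is u, but my single time constant did not fit red: at 3.0 h red held 56.1% starting material, more than my 50.2%, yet red's crossing came at 5.16 h, earlier than my 6.27 h. Amber holds 0% starting material; with the difference in time taken away, the same flask holds 56.1%, so that difference in time is the main reason. Red left until 8.0 h keeps u = 70.0% and stands past the crossing, so product should lead, somewhere between 35.0% and u. It gave product 67.6% and starting material 2.39%.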